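Early readings come first, in the larch flask and in the cooler ash run made before it.

in all of them: solid substrate 0.80 M; free catalyst 66 mM

| run | temperature | remark | time |
|---|---|---|---|
| larch | 40 °C | the very flask that is asked about, followed so far |  |
| ash | 25 °C | run made earlier |  |
| flask | 40 °C |  | 6.0 min |

| larch: time / min | larch: product / % | ash: time / min | ash: product / % |
|---|---|---|---|
| 0.250 | 13.2 | 0.500 | 17.5 |
| 0.500 | 27.1 | 1.00 | 39.1 |
| 1.00 | 47.4 | 2.00 | 70.8 |
| 2.00 | 60.1 | 4.00 | 89.9 |
| 4.00 | 63.3 | 8.00 | 95.1 |

(standard deviation of a reading: 0.5 percentage points)

- alpha: at 6.0 min take out 90 % of the product then present, then wait 3.0 min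
- gamma: change nothing and wait 3.0 min more
- eta: at 6.0 min add free catalyst, 50.0 % of the amount charged, then wait 3.0 min
- zeta: at 6.0 min raise the temperature by 25 K, then wait 3.0 min

- given per volume of solution although it is solid: solid substrate
- removed product is counted in
- at the start none of the solid substrate is in solution
- additions bring no volume worth counting

- product, in percent of the solid substrate first charged, at 6.0 min
- the remedy with the largest gain of product, or "none" below 2 percentage points (alpha / gamma / eta / zeta / none)
- product present, with what was taken out counted in, in percent of the solid substrate first charged, after gamma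
- product present, with what was taken out counted in, in percent of the solid substrate first charged, after eta

The larch run goes from 13.2 % at 0.250 min to 27.1 % at 0.500 min: twice the product in twice the time. The rate holds level over that stretch, so I take the substrate in solution as the concentration that sets the order. Later, with the solid dissolved, I expect that substrate to fall pseudo-first-order under whatever catalyst lives.

So I carry one quantity, the reach: the natural logarithm of the factor by which the catalyst alive at a given time can still shrink the unconverted remainder. I take 63.3 % as the larch plateau. The ash run passes it, so I do not look to product for the stop in larch. At 2.00 min the reach is then 0.0836.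

The gap to the plateau falls from 16 percentage points to 3.2 points within 1.00 min, which gives a decay constant of 1.60 min⁻¹. Carried forward, the reach at 6.0 min is 1.37 × 10⁻⁴, so I commit to about 63.3 % now and after gamma, and with that reach I expect no gain from alpha or zeta. Carried back, a full dose has 2.06 and the eta dose 1.03, so eta should end near 86.9 %.

The weak link is that small gap, since each reading carries 0.5 points. Shifting the gap by 0.71 points either way moves the decay constant to 1.40 min⁻¹ or 1.85 min⁻¹. The eta dose's reach at the upper value is 1.70, and eta then spans 81.6 % to 93.3 %.

The forecast gives 63.5 % now (62.8 % to 64.3 %), 63.5 % after gamma (62.8 % to 64.5 %), and eta as best with 83 % (76 % to 88 %), on the ground “Fresh catalyst should work”. My eta number stands above it.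

The flask gives 62.9 % now, 62.9 % after gamma and 93.2 % after eta, so eta is best, with a gain of 30 points.

    solid substrate ⇌ starting material, rate k1*(cs1 - [starting material]) while solid is left; crystals form when [starting material] > cs1 (solubility = 0.340 M, k = 0.0650 s⁻¹)
    free catalyst → spent catalyst B (k = 0.0290 s⁻¹, Ea = 92.0 kJ mol⁻¹)
    2 free catalyst → spent catalyst A (k = 0.120 M⁻¹ s⁻¹, Ea = 45.0 kJ mol⁻¹)
    starting material + free catalyst → free catalyst + product (k = 1.70 M⁻¹ s⁻¹, Ea = 56.0 kJ mol⁻¹)
    (constants at 40 °C)

The same flask without the turning of free catalyst into spent catalyst B leaves eta a gain of 0 points, and without the hold-up by dissolving, which is a part of the reason, 6.2 points. Measured on the result, the eta dose's reach is 1.70, more than the 1.03 I reckoned. In the second flask, the same recipe read at 1.5 min, I reckon the reach from the larch numbers as 0.186, which puts the remainder at 44.2 %; that flask holds 44 %, solid or dissolved.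

The numbers in the tables stem from a simulated flask on assumed constants; the scatter is artificial.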